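**Retrosynthetic overview**

1. Feature: in ring A (the benzene ring of the chromone) C5, C6 and C7 are substituted and only C8 carries hydrogen. Cutting the C4–C4a bond leaves a 4-alkyl-3,5-bis(benzyloxy)phenyl vinyl ether whose two carbons ortho to O1 (future C4a and C8) are equivalent, so ring closure can only give the 6-alkyl chromone.
2. Ring C: C4–C4a by intramolecular Friedel–Crafts acylation of a (Z)-3-aryloxy-2-arylacrylic acid; O1–C2 before that by addition–elimination of the symmetric ring A phenol on the enol tosylate of the ring B α-formyl arylacetate.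
3. Ring A phenol: 3,5-bis(benzyloxy)phenol, silyl ether, metalation between the two benzyloxy groups, opening of a chiral epoxide.
4. Ring B: 1,3-bis(methoxymethoxy)benzene, the same epoxide, Mitsunobu closure of the dihydrofuran (R carbinol to S ether), ortho-formylation, homologation to the arylacetate.
5. Both stereocentres come from one (R)-epoxide made from methyl (R)-glycerate acetonide. Ring order: dihydrofuran (step 10), then pyranone ring C (step 19); all five benzyl ethers fall in the last step.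

Key step: step 19

Remark: 3,5-bis(benzyloxy)phenol and 1,3-bis(methoxymethoxy)benzene are taken as catalogue chemicals; the tertiary alcohols are carried as benzyl ethers and the secondary alcohol of the ring A side chain is left free, because every protecting group has to survive both the hydroxide that frees the acrylic acid and the acidic acylation.

**Route**

Step 1
Reactants: 1 methyl (4R)-2,2-dimethyl-1,3-dioxolane-4-carboxylate
Product: 2 2-[(4R)-2,2-dimethyl-1,3-dioxolan-4-yl]propan-2-ol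
Conditions: MeMgBr (3 equiv), THF, 0 °C to rt; aq. NH4Cl
Reagents that add atoms: methylmagnesium bromide, C[Mg]Br
Why: Double Grignard addition to the ester should give the tertiary alcohol, with the acetonide inert and the stereocentre untouched.

Step 2
Reactants: 2 2-[(4R)-2,2-dimethyl-1,3-dioxolan-4-yl]propan-2-ol
Product: 3 (4R)-4-[2-(benzyloxy)propan-2-yl]-2,2-dimethyl-1,3-dioxolane
Conditions: NaH, BnBr, Bu4NI (cat.), DMF, 0 °C to rt
Reagents that add atoms: benzyl bromide, BrCc1ccccc1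
Why: Williamson etherification of the tertiary alkoxide with a reactive benzylic halide, with iodide catalysis offsetting the hindrance.

Step 3
Reactants: 3 (4R)-4-[2-(benzyloxy)propan-2-yl]-2,2-dimethyl-1,3-dioxolane
Product: 4 (2R)-3-(benzyloxy)-3-methylbutane-1,2-diol
Conditions: AcOH/H2O (4:1), 45 °C
Reagents that add atoms: none
Why: Acid-catalysed acetal hydrolysis; the tertiary benzyl ether should stay because its ionisation is disfavoured by the oxygen on the neighbouring carbon.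

Step 4
Reactants: 4 (2R)-3-(benzyloxy)-3-methylbutane-1,2-diol
Product: 6 (2R)-2-[2-(benzyloxy)propan-2-yl]oxirane, via primary tosylate 5 (not isolated)
Conditions: TsCl, pyridine, CH2Cl2, 0 °C; then K2CO3, MeOH, rt
Reagents that add atoms: none
Why: Selective sulfonylation of the primary hydroxyl and intramolecular Williamson displacement by the secondary alkoxide close the epoxide without breaking a bond at the stereocentre, and the benzylated tertiary oxygen rules out a Payne rearrangement.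

Step 5
Reactants: 7 3,5-bis(benzyloxy)phenol
Product: 8 [3,5-bis(benzyloxy)phenoxy]tri(propan-2-yl)silane
Conditions: i-Pr3SiCl, imidazole, DMF, rt
Reagents that add atoms: chlorotri(propan-2-yl)silane, CC(C)[Si](Cl)(C(C)C)C(C)C
Why: Phenol silylation; the bulky silyl ether neither directs nor allows metalation at the carbons next to it.

Step 6
Reactants: 8 [3,5-bis(benzyloxy)phenoxy]tri(propan-2-yl)silane; 6 (2R)-2-[2-(benzyloxy)propan-2-yl]oxirane
Product: 10 (2R)-3-(benzyloxy)-1-{2,6-bis(benzyloxy)-4-[tri(propan-2-yl)silyloxy]phenyl}-3-methylbutan-2-ol, via aryllithium 9 (not isolated)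
Conditions: n-BuLi, THF, 0 °C; then −78 °C, 6, BF3·OEt2
Reagents that add atoms: none
Why: Directed ortho-metalation at the carbon flanked by two benzyloxy groups, then BF3-promoted SN2 opening of the terminal epoxide carbon, which leaves the stereocentre of 6 untouched.

Step 7
Reactants: 10 (2R)-3-(benzyloxy)-1-{2,6-bis(benzyloxy)-4-[tri(propan-2-yl)silyloxy]phenyl}-3-methylbutan-2-ol
Product: 11 3,5-bis(benzyloxy)-4-[(2R)-3-(benzyloxy)-2-hydroxy-3-methylbutyl]phenol
Conditions: Bu4NF, THF, 0 °C; aq. NH4Cl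
Reagents that add atoms: none
Why: Fluoride cleavage of the aryl silyl ether frees the symmetric ring A phenol without touching the benzyl ethers.

Step 8
Reactants: 12 1,3-bis(methoxymethoxy)benzene; 6 (2R)-2-[2-(benzyloxy)propan-2-yl]oxirane
Product: 14 (2R)-3-(benzyloxy)-1-[2,6-bis(methoxymethoxy)phenyl]-3-methylbutan-2-ol, via aryllithium 13 (not isolated)
Conditions: n-BuLi, THF, 0 °C to rt; then −78 °C, 6, BF3·OEt2
Reagents that add atoms: none
Why: Directed ortho-metalation between the two methoxymethyl ethers and the same BF3-promoted epoxide opening at the terminal carbon.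

Step 9
Reactants: 14 (2R)-3-(benzyloxy)-1-[2,6-bis(methoxymethoxy)phenyl]-3-methylbutan-2-ol
Product: 15 2-[(2R)-3-(benzyloxy)-2-hydroxy-3-methylbutyl]benzene-1,3-diol
Conditions: HCl (cat.), MeOH, 40 °C
Reagents that add atoms: none
Why: Acid-catalysed transacetalisation removes both methoxymethyl ethers and leaves a resorcinol whose two hydroxyls are equivalent.

Step 10
Reactants: 15 2-[(2R)-3-(benzyloxy)-2-hydroxy-3-methylbutyl]benzene-1,3-diol
Product: 16 (2S)-2-[2-(benzyloxy)propan-2-yl]-2,3-dihydro-1-benzofuran-4-ol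
Conditions: PPh3, DIAD, THF, 0 °C to rt
Reagents that add atoms: none
Why: Mitsunobu cyclodehydration: the oxyphosphonium of the secondary alcohol is displaced 5-exo-tet by a phenol oxygen with inversion, turning the R carbinol into the S dihydrofuran centre, and either phenol gives the same product.

Step 11
Reactants: 16 (2S)-2-[2-(benzyloxy)propan-2-yl]-2,3-dihydro-1-benzofuran-4-ol
Product: 17 (2S)-2-[2-(benzyloxy)propan-2-yl]-4-hydroxy-2,3-dihydro-1-benzofuran-5-carbaldehyde
Conditions: MgCl2, Et3N, (CH2O)n, MeCN, reflux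
Reagents that add atoms: paraformaldehyde (formaldehyde), C=O
Why: Magnesium-mediated ortho-formylation of phenols (Casnati–Skattebøl) delivers formaldehyde within the magnesium phenoxide, so only the one free ortho carbon (C5) can react.

Step 12
Reactants: 17 (2S)-2-[2-(benzyloxy)propan-2-yl]-4-hydroxy-2,3-dihydro-1-benzofuran-5-carbaldehyde
Product: 18 (2S)-4-(benzyloxy)-2-[2-(benzyloxy)propan-2-yl]-2,3-dihydro-1-benzofuran-5-carbaldehyde
Conditions: BnBr, K2CO3, DMF, 50 °C
Reagents that add atoms: benzyl bromide, BrCc1ccccc1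
Why: Williamson benzylation of the salicylaldehyde hydroxyl, which becomes the protected oxygen ortho to the future C3 aryl bond.

Step 13
Reactants: 18 (2S)-4-(benzyloxy)-2-[2-(benzyloxy)propan-2-yl]-2,3-dihydro-1-benzofuran-5-carbaldehyde
Product: 19 (2S)-4-(benzyloxy)-2-[2-(benzyloxy)propan-2-yl]-5-[2-(methylsulfanyl)-2-(methylsulfinyl)ethenyl]-2,3-dihydro-1-benzofuran
Conditions: CH3S(O)CH2SCH3, BnMe3NOH (cat.), THF, reflux
Reagents that add atoms: methyl (methylsulfanyl)methyl sulfoxide, CS(=O)CSC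
Why: Knoevenagel-type condensation of the aldehyde with the formaldehyde dithioacetal S-oxide, the first half of the Ogura–Tsuchihashi arylacetic ester homologation.

Step 14
Reactants: 19 (2S)-4-(benzyloxy)-2-[2-(benzyloxy)propan-2-yl]-5-[2-(methylsulfanyl)-2-(methylsulfinyl)ethenyl]-2,3-dihydro-1-benzofuran
Product: 20 methyl {(2S)-4-(benzyloxy)-2-[2-(benzyloxy)propan-2-yl]-2,3-dihydro-1-benzofuran-5-yl}acetate
Conditions: HCl, MeOH, 0 °C to rt
Reagents that add atoms: methanol, CO
Why: Acid alcoholysis of the ketene dithioacetal S-oxide gives the arylacetic ester, and benzyl ethers are stable to methanolic HCl at this temperature.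

Step 15
Reactants: 20 methyl {(2S)-4-(benzyloxy)-2-[2-(benzyloxy)propan-2-yl]-2,3-dihydro-1-benzofuran-5-yl}acetate
Product: 21 methyl (2Z)-2-{(2S)-4-(benzyloxy)-2-[2-(benzyloxy)propan-2-yl]-2,3-dihydro-1-benzofuran-5-yl}-3-hydroxyprop-2-enoate
Conditions: NaH, HCO2Me, THF, 0 °C to rt; dilute HCl
Reagents that add atoms: methyl formate, COC=O
Why: Crossed Claisen condensation with methyl formate, driven by the stabilised enolate, gives the α-formyl ester as its hydrogen-bonded enol.

Step 16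
Reactants: 21 methyl (2Z)-2-{(2S)-4-(benzyloxy)-2-[2-(benzyloxy)propan-2-yl]-2,3-dihydro-1-benzofuran-5-yl}-3-hydroxyprop-2-enoate
Product: 22 methyl (2Z)-2-{(2S)-4-(benzyloxy)-2-[2-(benzyloxy)propan-2-yl]-2,3-dihydro-1-benzofuran-5-yl}-3-[(4-methylbenzenesulfonyl)oxy]prop-2-enoate
Conditions: TsCl, N-methylimidazole, LiOH·H2O, toluene, 0 °C to rt
Reagents that add atoms: 4-methylbenzenesulfonyl chloride, Cc1ccc(cc1)S(Cl)(=O)=O
Why: O-sulfonylation of the lithium-chelated enolate should place the sulfonyloxy group cis to the ester (Z enol tosylate).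

Step 17
Reactants: 22 methyl (2Z)-2-{(2S)-4-(benzyloxy)-2-[2-(benzyloxy)propan-2-yl]-2,3-dihydro-1-benzofuran-5-yl}-3-[(4-methylbenzenesulfonyl)oxy]prop-2-enoate; 11 3,5-bis(benzyloxy)-4-[(2R)-3-(benzyloxy)-2-hydroxy-3-methylbutyl]phenol
Product: 23 methyl (2Z)-2-{(2S)-4-(benzyloxy)-2-[2-(benzyloxy)propan-2-yl]-2,3-dihydro-1-benzofuran-5-yl}-3-{3,5-bis(benzyloxy)-4-[(2R)-3-(benzyloxy)-2-hydroxy-3-methylbutyl]phenoxy}prop-2-enoate
Conditions: Cs2CO3, MeCN, 0 °C to rt
Reagents that add atoms: none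
Why: Addition–elimination (vinylic nucleophilic substitution) of the phenoxide at the unsubstituted β-carbon should proceed with retention of the Z geometry, and carbonate deprotonates only the phenol, so the secondary alcohol does not compete.

Step 18
Reactants: 23 methyl (2Z)-2-{(2S)-4-(benzyloxy)-2-[2-(benzyloxy)propan-2-yl]-2,3-dihydro-1-benzofuran-5-yl}-3-{3,5-bis(benzyloxy)-4-[(2R)-3-(benzyloxy)-2-hydroxy-3-methylbutyl]phenoxy}prop-2-enoate
Product: 24 (2Z)-2-{(2S)-4-(benzyloxy)-2-[2-(benzyloxy)propan-2-yl]-2,3-dihydro-1-benzofuran-5-yl}-3-{3,5-bis(benzyloxy)-4-[(2R)-3-(benzyloxy)-2-hydroxy-3-methylbutyl]phenoxy}prop-2-enoic acid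
Conditions: LiOH·H2O, THF/MeOH/H2O, rt to 40 °C; 1 M HCl to pH 3
Reagents that add atoms: lithium hydroxide, [Li+].[OH-]
Why: Ester saponification as in known hydrolyses of 3-aryloxyacrylates; every other group is an ether or an alcohol and is inert to hydroxide.

Step 19
Reactants: 24 (2Z)-2-{(2S)-4-(benzyloxy)-2-[2-(benzyloxy)propan-2-yl]-2,3-dihydro-1-benzofuran-5-yl}-3-{3,5-bis(benzyloxy)-4-[(2R)-3-(benzyloxy)-2-hydroxy-3-methylbutyl]phenoxy}prop-2-enoic acid
Product: 27 5,7-bis(benzyloxy)-3-{(2S)-4-(benzyloxy)-2-[2-(benzyloxy)propan-2-yl]-2,3-dihydro-1-benzofuran-5-yl}-6-[(2R)-3-(benzyloxy)-2-hydroxy-3-methylbutyl]-4H-chromen-4-one, via acyl trifluoroacetate 25 (not isolated), via cyclised trifluoroacetate 26 (not isolated)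
Conditions: (CF3CO)2O (4 equiv), CH2Cl2, 0 °C to rt; evaporate; K2CO3 (cat.), MeOH, 0 °C
Reagents that add atoms: none
Why: (CF3CO)2O converts the carboxylic acid into the acyl trifluoroacetate and caps the side-chain hydroxyl as a transient trifluoroacetate, the CF3CO2H set free assists ionisation to an acylium ion stabilised by the β-aryloxy group, and this ion is attacked by the ring A carbon ortho to O1 and para to a benzyloxy group, after which loss of a proton restores the arene. The closest known reaction type is the intramolecular Friedel–Crafts acylation of 3-aryloxyacrylic acids to 4H-chromen-4-ones (Ruhemann-type closure), run here with the mild anhydride activation used for acylating phloroglucinol ethers. Ring C closes as a six-membered ring by formation of the C4–C4a bond, 6-exo-trig at the acyl carbon with the attacked arene π bond inside the new ring. No stereocentre is formed, and the two existing ones are remote from the reacting atoms and resist ionisation because each carbinol carbon has an oxygen on the neighbouring carbon. The step needs site selectivity, Z geometry and chemoselectivity: the two carbons ortho to O1 are interchangeable because ring A carries benzyloxy groups at both meta positions and the side chain para to O1, so only the 6-alkyl chromone can form; the Z acid is set in steps 16 and 17 and any E isomer can still rotate about C2–C3 at the acylium stage, where the ketene–oxocarbenium resonance form lowers the barrier; and the benzyl group on the ring B oxygen ortho to the acrylic carbon keeps that oxygen from lactonising onto the activated acid. Catalytic K2CO3 in methanol then removes the transient trifluoroacetate.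

Step 20
Reactants: 27 5,7-bis(benzyloxy)-3-{(2S)-4-(benzyloxy)-2-[2-(benzyloxy)propan-2-yl]-2,3-dihydro-1-benzofuran-5-yl}-6-[(2R)-3-(benzyloxy)-2-hydroxy-3-methylbutyl]-4H-chromen-4-one
Product: 28 5,7-dihydroxy-6-[(2R)-2,3-dihydroxy-3-methylbutyl]-3-[(2S)-4-hydroxy-2-(2-hydroxypropan-2-yl)-2,3-dihydro-1-benzofuran-5-yl]-4H-chromen-4-one
Conditions: H2 (1 atm), Pd(OH)2 on carbon, EtOAc/MeOH, rt
Reagents that add atoms: none
Why: Hydrogenolysis of the five benzyl ethers; the C2=C3 bond of the chromone is a vinylogous ester and should be reduced far more slowly, and no stereocentre sits on a benzylic C–O bond.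

**Compound list**

1 | methyl (4R)-2,2-dimethyl-1,3-dioxolane-4-carboxylate | COC(=O)[C@H]1COC(C)(C)O1 | starting material
2 | 2-[(4R)-2,2-dimethyl-1,3-dioxolan-4-yl]propan-2-ol | CC(C)(O)[C@H]1COC(C)(C)O1 | intermediate
3 | (4R)-4-[2-(benzyloxy)propan-2-yl]-2,2-dimethyl-1,3-dioxolane | CC(C)(OCc1ccccc1)[C@H]1COC(C)(C)O1 | intermediate
4 | (2R)-3-(benzyloxy)-3-methylbutane-1,2-diol | CC(C)(OCc1ccccc1)[C@H](O)CO | intermediate
5 | (2R)-3-(benzyloxy)-2-hydroxy-3-methylbutyl 4-methylbenzenesulfonate (not isolated) | CC(C)(OCc1ccccc1)[C@H](O)COS(=O)(=O)c1ccc(C)cc1 | intermediate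
6 | (2R)-2-[2-(benzyloxy)propan-2-yl]oxirane | CC(C)(OCc1ccccc1)[C@H]1CO1 | intermediate
7 | 3,5-bis(benzyloxy)phenol | Oc1cc(OCc2ccccc2)cc(OCc2ccccc2)c1 | starting material
8 | [3,5-bis(benzyloxy)phenoxy]tri(propan-2-yl)silane | CC(C)[Si](Oc1cc(OCc2ccccc2)cc(OCc2ccccc2)c1)(C(C)C)C(C)C | intermediate
9 | {2,6-bis(benzyloxy)-4-[tri(propan-2-yl)silyloxy]phenyl}lithium (not isolated) | [Li]c1c(OCc2ccccc2)cc(O[Si](C(C)C)(C(C)C)C(C)C)cc1OCc1ccccc1 | intermediate
10 | (2R)-3-(benzyloxy)-1-{2,6-bis(benzyloxy)-4-[tri(propan-2-yl)silyloxy]phenyl}-3-methylbutan-2-ol | CC(C)(OCc1ccccc1)[C@H](O)Cc1c(OCc2ccccc2)cc(O[Si](C(C)C)(C(C)C)C(C)C)cc1OCc1ccccc1 | intermediate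
11 | 3,5-bis(benzyloxy)-4-[(2R)-3-(benzyloxy)-2-hydroxy-3-methylbutyl]phenol | CC(C)(OCc1ccccc1)[C@H](O)Cc1c(OCc2ccccc2)cc(O)cc1OCc1ccccc1 | intermediate
12 | 1,3-bis(methoxymethoxy)benzene | COCOc1cccc(OCOC)c1 | starting material
13 | [2,6-bis(methoxymethoxy)phenyl]lithium (not isolated) | [Li]c1c(OCOC)cccc1OCOC | intermediate
14 | (2R)-3-(benzyloxy)-1-[2,6-bis(methoxymethoxy)phenyl]-3-methylbutan-2-ol | CC(C)(OCc1ccccc1)[C@H](O)Cc1c(OCOC)cccc1OCOC | intermediate
15 | 2-[(2R)-3-(benzyloxy)-2-hydroxy-3-methylbutyl]benzene-1,3-diol | CC(C)(OCc1ccccc1)[C@H](O)Cc1c(O)cccc1O | intermediate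
16 | (2S)-2-[2-(benzyloxy)propan-2-yl]-2,3-dihydro-1-benzofuran-4-ol | Oc1cccc2c1C[C@@H](C(C)(C)OCc1ccccc1)O2 | intermediate
17 | (2S)-2-[2-(benzyloxy)propan-2-yl]-4-hydroxy-2,3-dihydro-1-benzofuran-5-carbaldehyde | O=Cc1ccc2c(c1O)C[C@@H](C(C)(C)OCc1ccccc1)O2 | intermediate
18 | (2S)-4-(benzyloxy)-2-[2-(benzyloxy)propan-2-yl]-2,3-dihydro-1-benzofuran-5-carbaldehyde | O=Cc1ccc2c(c1OCc1ccccc1)C[C@@H](C(C)(C)OCc1ccccc1)O2 | intermediate
19 | (2S)-4-(benzyloxy)-2-[2-(benzyloxy)propan-2-yl]-5-[2-(methylsulfanyl)-2-(methylsulfinyl)ethenyl]-2,3-dihydro-1-benzofuran (mixture at the double bond and at sulfur) | CSC(=Cc1ccc2c(c1OCc1ccccc1)C[C@@H](C(C)(C)OCc1ccccc1)O2)S(C)=O | intermediate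
20 | methyl {(2S)-4-(benzyloxy)-2-[2-(benzyloxy)propan-2-yl]-2,3-dihydro-1-benzofuran-5-yl}acetate | COC(=O)Cc1ccc2c(c1OCc1ccccc1)C[C@@H](C(C)(C)OCc1ccccc1)O2 | intermediate
21 | methyl (2Z)-2-{(2S)-4-(benzyloxy)-2-[2-(benzyloxy)propan-2-yl]-2,3-dihydro-1-benzofuran-5-yl}-3-hydroxyprop-2-enoate | O/C=C(/c1ccc2c(c1OCc1ccccc1)C[C@@H](C(C)(C)OCc1ccccc1)O2)C(=O)OC | intermediate
22 | methyl (2Z)-2-{(2S)-4-(benzyloxy)-2-[2-(benzyloxy)propan-2-yl]-2,3-dihydro-1-benzofuran-5-yl}-3-[(4-methylbenzenesulfonyl)oxy]prop-2-enoate | Cc1ccc(cc1)S(=O)(=O)O/C=C(/c1ccc2c(c1OCc1ccccc1)C[C@@H](C(C)(C)OCc1ccccc1)O2)C(=O)OC | intermediate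
23 | methyl (2Z)-2-{(2S)-4-(benzyloxy)-2-[2-(benzyloxy)propan-2-yl]-2,3-dihydro-1-benzofuran-5-yl}-3-{3,5-bis(benzyloxy)-4-[(2R)-3-(benzyloxy)-2-hydroxy-3-methylbutyl]phenoxy}prop-2-enoate | CC(C)(OCc1ccccc1)[C@H](O)Cc1c(OCc2ccccc2)cc(O/C=C(/c2ccc3c(c2OCc2ccccc2)C[C@@H](C(C)(C)OCc2ccccc2)O3)C(=O)OC)cc1OCc1ccccc1 | intermediate
24 | (2Z)-2-{(2S)-4-(benzyloxy)-2-[2-(benzyloxy)propan-2-yl]-2,3-dihydro-1-benzofuran-5-yl}-3-{3,5-bis(benzyloxy)-4-[(2R)-3-(benzyloxy)-2-hydroxy-3-methylbutyl]phenoxy}prop-2-enoic acid | CC(C)(OCc1ccccc1)[C@H](O)Cc1c(OCc2ccccc2)cc(O/C=C(/c2ccc3c(c2OCc2ccccc2)C[C@@H](C(C)(C)OCc2ccccc2)O3)C(=O)O)cc1OCc1ccccc1 | intermediate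
25 | mixed trifluoroacetic anhydride of acid 24 with the side-chain hydroxyl as trifluoroacetate (not isolated) | CC(C)(OCc1ccccc1)[C@H](OC(=O)C(F)(F)F)Cc1c(OCc2ccccc2)cc(O/C=C(/c2ccc3c(c2OCc2ccccc2)C[C@@H](C(C)(C)OCc2ccccc2)O3)C(=O)OC(=O)C(F)(F)F)cc1OCc1ccccc1 | intermediate
26 | (2R)-3-(benzyloxy)-1-[5,7-bis(benzyloxy)-3-{(2S)-4-(benzyloxy)-2-[2-(benzyloxy)propan-2-yl]-2,3-dihydro-1-benzofuran-5-yl}-4-oxo-4H-chromen-6-yl]-3-methylbutan-2-yl trifluoroacetate (not isolated) | CC(C)(OCc1ccccc1)[C@H](OC(=O)C(F)(F)F)Cc1c(OCc2ccccc2)cc2occ(-c3ccc4c(c3OCc3ccccc3)C[C@@H](C(C)(C)OCc3ccccc3)O4)c(=O)c2c1OCc1ccccc1 | intermediate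
27 | 5,7-bis(benzyloxy)-3-{(2S)-4-(benzyloxy)-2-[2-(benzyloxy)propan-2-yl]-2,3-dihydro-1-benzofuran-5-yl}-6-[(2R)-3-(benzyloxy)-2-hydroxy-3-methylbutyl]-4H-chromen-4-one | CC(C)(OCc1ccccc1)[C@H](O)Cc1c(OCc2ccccc2)cc2occ(-c3ccc4c(c3OCc3ccccc3)C[C@@H](C(C)(C)OCc3ccccc3)O4)c(=O)c2c1OCc1ccccc1 | intermediate
28 | 5,7-dihydroxy-6-[(2R)-2,3-dihydroxy-3-methylbutyl]-3-[(2S)-4-hydroxy-2-(2-hydroxypropan-2-yl)-2,3-dihydro-1-benzofuran-5-yl]-4H-chromen-4-one | CC(C)(O)[C@H](O)Cc1c(O)cc2occ(-c3ccc4c(c3O)C[C@@H](C(C)(C)O)O4)c(=O)c2c1O | target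

**Count and risks**

Total step count: 20. Longest linear sequence: 17 steps (steps 1–4, 8–16 and 17–20).

Steps most likely to fail:

Step 19. The acylium ion may close too slowly if the E acid does not equilibrate, so that attack of the ring B ortho-benzyloxy oxygen with loss of benzyl (lactonisation) or acid-induced benzyl migration on ring A takes over. The fallback is the classical deoxybenzoin route to the chromone. It sets out from 20 and 10: saponification of 20 (LiOH, THF/H2O) should give {(2S)-4-(benzyloxy)-2-[2-(benzyloxy)propan-2-yl]-2,3-dihydro-1-benzofuran-5-yl}acetic acid F1. Acylation of silyl ether 10 with F1 and (CF3CO)2O in CH2Cl2 at one of its two equivalent free ring carbons should give the silyl ketone trifluoroacetate F2. K2CO3 in MeOH and then Bu4NF should take off the trifluoroacetate and the silyl group to give the 2-hydroxydeoxybenzoin F3. Heating F3 with N,N-dimethylformamide dimethyl acetal in toluene closes ring C by enaminone formation and loss of dimethylamine and comes back to the route at 27.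

Step 6. Deprotonation at a benzylic CH2 of the benzyl ethers, followed by [1,2]-Wittig rearrangement, may compete with ring metalation at 0 °C. The fallback generates the same aryllithium by halogen–metal exchange in the cold: bromination of 8 with NBS in MeCN at −20 °C, steered to the carbon between the benzyloxy groups by the bulk of the silyl ether, should give [4-bromo-3,5-bis(benzyloxy)phenoxy]tri(propan-2-yl)silane F5. F5 with n-BuLi at −78 °C gives 9 without warming, and 6 with BF3·OEt2 then returns to the route at 10.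

Step 17. The phenoxide may attack sulfur of the enol tosylate (sulfonyl transfer to the phenol) instead of the β-carbon, and reversible phenoxide addition may erode the Z geometry. The fallback replaces the sulfonate by a vinylogous acyl chloride, which has no second electrophilic site: enol 21 with (COCl)2 and catalytic DMF in CH2Cl2 should give methyl (2Z)-2-{(2S)-4-(benzyloxy)-2-[2-(benzyloxy)propan-2-yl]-2,3-dihydro-1-benzofuran-5-yl}-3-chloroprop-2-enoate F4. Displacement of chloride from F4 by phenol 11 (K2CO3, DABCO cat., DMF, rt) comes back to the route at 23.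

**Further compounds**

F1 | step 19 | {(2S)-4-(benzyloxy)-2-[2-(benzyloxy)propan-2-yl]-2,3-dihydro-1-benzofuran-5-yl}acetic acid | OC(=O)Cc1ccc2c(c1OCc1ccccc1)C[C@@H](C(C)(C)OCc1ccccc1)O2
F2 | step 19 | (2R)-3-(benzyloxy)-1-{2,6-bis(benzyloxy)-3-[({(2S)-4-(benzyloxy)-2-[2-(benzyloxy)propan-2-yl]-2,3-dihydro-1-benzofuran-5-yl}acetyl)]-4-[tri(propan-2-yl)silyloxy]phenyl}-3-methylbutan-2-yl trifluoroacetate | CC(C)(OCc1ccccc1)[C@H](OC(=O)C(F)(F)F)Cc1c(OCc2ccccc2)cc(O[Si](C(C)C)(C(C)C)C(C)C)c(C(=O)Cc2ccc3c(c2OCc2ccccc2)C[C@@H](C(C)(C)OCc2ccccc2)O3)c1OCc1ccccc1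
F3 | step 19 | 1-{2,4-bis(benzyloxy)-3-[(2R)-3-(benzyloxy)-2-hydroxy-3-methylbutyl]-6-hydroxyphenyl}-2-{(2S)-4-(benzyloxy)-2-[2-(benzyloxy)propan-2-yl]-2,3-dihydro-1-benzofuran-5-yl}ethan-1-one | CC(C)(OCc1ccccc1)[C@H](O)Cc1c(OCc2ccccc2)cc(O)c(C(=O)Cc2ccc3c(c2OCc2ccccc2)C[C@@H](C(C)(C)OCc2ccccc2)O3)c1OCc1ccccc1
F4 | step 17 | methyl (2Z)-2-{(2S)-4-(benzyloxy)-2-[2-(benzyloxy)propan-2-yl]-2,3-dihydro-1-benzofuran-5-yl}-3-chloroprop-2-enoate | Cl/C=C(/c1ccc2c(c1OCc1ccccc1)C[C@@H](C(C)(C)OCc1ccccc1)O2)C(=O)OC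
F5 | step 6 | [4-bromo-3,5-bis(benzyloxy)phenoxy]tri(propan-2-yl)silane | CC(C)[Si](Oc1cc(OCc2ccccc2)c(Br)c(OCc2ccccc2)c1)(C(C)C)C(C)C
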